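## Retrosynthetic overview

1. Calamenene numbering is used: C1 = CHMe, C4 = CH‑iPr, C4a/C8a = ring fusion, C6–Me, C7–OH, C8 = biaryl carbon. The last disconnection is the C8–C8' axis, made by oxidative coupling of two molecules of (1S,4S)‑7‑hydroxycalamenene, whose only free ortho/para position is C8.
2. Key disconnection: the carbocycle C1–C2–C3–C4–C4a–C8a and the whole arene go back to a monocyclic 2‑diazo‑7‑methylidenecycloheptanone plus MeC≡CSMe. A photochemical Wolff shift moves C8a from the carbonyl carbon (C7) to the diazo carbon (C4a). This contracts the seven‑membered ring to the six‑membered one and expels C7 as a ketene carbon, and the vinylketene then runs a Danheiser‑type benzannulation.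
3. Enabling feature: in the arene, the hydroxyl carbon C7 lies para to C4a, C6–Me is ortho to it, and an unsubstituted C8 sits between C7 and C8a. This is exactly the pattern a vinylketene–alkyne benzannulation delivers. C7 can therefore be folded back as a one‑carbon bridge between C4a and C8a, which turns the tetralin into a cycloheptanone with both stereocentres on its beta carbons.
4. The cis‑3,6‑disubstituted cycloheptanone comes from cyclohepta‑2,6‑dienone by two catalyst‑controlled copper‑catalysed conjugate additions (iPr, then Me). The second enolate brings in C8 as a methylidene and the other alpha carbon takes the diazo group. SMe (at C5) is the removable activator of the alkyne.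
5. Order of rings: seven‑membered ring (purchased), then six‑membered carbocycle and arene together (key step), then biaryl.

Key step: step 8

Assumption: the given structure fixes four stereocentres but not the configuration of the C8–C8' axis. The axis is taken as it forms under substrate control, and atropisomers, should both form, are separated by chromatography.

Ligand L = O,O'-(1,1'-binaphthalene-2,2'-diyl) N,N-bis(1-phenylethyl)phosphoramidite. Its sense of induction is assigned by analogy with cyclohex‑2‑enone and cyclohept‑2‑enone.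

## Route

Step 1
Reactants: 1 cycloheptanone
Product: 2 cyclohepta-2,6-dien-1-one
Conditions: IBX (3 equiv), PhF/DMSO 2:1, 75 °C
Reagents that add atoms: none
Why: IBX dehydrogenation of ketones (enol attack on iodine, then elimination) is applied twice, and the amount of oxidant and the temperature are set so that the reaction should stop at the cross‑conjugated dienone before tropone forms.

Step 2
Reactants: 2 cyclohepta-2,6-dien-1-one
Product: 3 (6R)-6-(propan-2-yl)cyclohept-2-en-1-one
Conditions: Zn(iPr)2 (1.2 equiv), Cu(OTf)2 (2.5 mol %), (R,S,S)-L (5 mol %), toluene, −30 °C; then 1 M HCl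
Reagents that add atoms: diisopropylzinc, CC(C)[Zn]C(C)C
Why: Copper‑catalysed asymmetric conjugate addition of a dialkylzinc, with close precedent on cyclohept‑2‑enone and on cross‑conjugated cyclic dienones: the chiral copper complex selects one enantiotopic alkene face and so sets the isopropyl‑bearing centre as R, and the zinc dienolate formed is inert to a second addition.

Step 3
Reactants: 3 (6R)-6-(propan-2-yl)cyclohept-2-en-1-one
Product: 5 {[(3S,6R)-3-methyl-6-(propan-2-yl)cyclohept-1-en-1-yl]oxy}trimethylsilane, via methylzinc enolate 4 (not isolated)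
Conditions: ZnMe2 (1.5 equiv), Cu(OTf)2 (2.5 mol %), (S,R,R)-L (5 mol %), toluene, −25 °C; then Me3SiOTf, 0 °C to rt; Et3N, cold water
Reagents that add atoms: dimethylzinc, C[Zn]C; trimethylsilyl trifluoromethanesulfonate, C[Si](C)(C)OS(=O)(=O)C(F)(F)F
Why: Second copper‑catalysed asymmetric conjugate addition, now with the mirror‑image ligand so that catalyst control overrides the weak bias of the remote isopropyl group and places the methyl group cis to it (S centre), while silylation of zinc enolate 4 fixes the enol double bond on the methyl side of the carbonyl group.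

Step 4
Reactants: 5 {[(3S,6R)-3-methyl-6-(propan-2-yl)cyclohept-1-en-1-yl]oxy}trimethylsilane
Product: 6 (3S,6R)-2-[(dimethylamino)methyl]-3-methyl-6-(propan-2-yl)cycloheptan-1-one (C2 epimers)
Conditions: Me2N=CH2 I (Eschenmoser's salt, 1.2 equiv), CH2Cl2, rt; 1 M NaOH work-up
Reagents that add atoms: dimethyl(methylidene)ammonium iodide, C=[N+](C)C.[I-]
Why: Mannich aminomethylation of a silyl enol ether with a preformed iminium salt occurs only at the enol carbon fixed in step 3, and the new alpha stereocentre is of no consequence because it becomes sp2 in step 5.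

Step 5
Reactants: 6 (3S,6R)-2-[(dimethylamino)methyl]-3-methyl-6-(propan-2-yl)cycloheptan-1-one
Product: 8 (3S,6R)-3-methyl-2-methylidene-6-(propan-2-yl)cycloheptan-1-one, via methiodide 7 (not isolated)
Conditions: MeI (5 equiv), Et2O, rt; then sat. aq NaHCO3/CH2Cl2, rt; used at once
Reagents that add atoms: iodomethane, CI (enters 7 only and leaves again with trimethylamine; no atom of it stays in 8)
Why: Quaternisation and Hofmann‑type beta‑elimination (E1cB) of a Mannich base is the standard alpha‑methylenation of ketones, and the weak base should leave the adjacent stereocentre and the exocyclic position of the double bond untouched.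

Step 6
Reactants: 8 (3S,6R)-3-methyl-2-methylidene-6-(propan-2-yl)cycloheptan-1-one
Product: 10 (3S,6S)-2-diazo-6-methyl-7-methylidene-3-(propan-2-yl)cycloheptan-1-one, via trifluoroacetyl ketone 9 (not isolated)
Conditions: LiN(SiMe3)2, THF, −78 °C; CF3CO2CH2CF3; 5% HCl work-up; then MsN3, Et3N, H2O (1 equiv), MeCN, rt
Reagents that add atoms: methanesulfonyl azide, CS(=O)(=O)N=[N+]=[N-] (both nitrogen atoms of the diazo group); 2,2,2-trifluoroethyl trifluoroacetate, FC(F)(F)COC(=O)C(F)(F)F (trifluoroacetyl group of 9 only, lost again)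
Why: Detrifluoroacetylative diazo transfer (a deacylative Regitz diazo transfer devised for enones): kinetic deprotonation can only occur at the alpha' CH2, Claisen‑type trifluoroacetylation activates that carbon, and the sulfonyl azide then transfers N2 with loss of the trifluoroacetyl group, no stereocentre being touched.

Step 7
Reactants: 11 prop-1-yn-1-ylmagnesium bromide
Product: 12 1-(methylsulfanyl)prop-1-yne
Conditions: MeSSMe, THF, 0 °C to rt; water; fractional distillation
Reagents that add atoms: dimethyl disulfide, CSSC
Why: Sulfenylation of an alkynyl Grignard reagent with a disulfide (nucleophilic substitution at sulfur) gives the alkynyl thioether.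

Step 8
Reactants: 10 (3S,6S)-2-diazo-6-methyl-7-methylidene-3-(propan-2-yl)cycloheptan-1-one; 12 1-(methylsulfanyl)prop-1-yne
Product: 17 (5S,8S)-3,8-dimethyl-4-(methylsulfanyl)-5-(propan-2-yl)-5,6,7,8-tetrahydronaphthalen-2-ol, via ring-contracted vinylketene 13 (not isolated), via spirocyclobutenone 14 (not isolated), via dienylketene 15 (not isolated), via cyclohexadienone 16 (not isolated)
Conditions: 12 (3 equiv), hν (medium-pressure Hg lamp, Pyrex filter), CH2Cl2, 25 °C until N2 evolution ends; then toluene, 110 °C
Reagents that add atoms: none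
Why: Proposed new method: irradiation expels N2 from the s‑Z‑locked cyclic diazo ketone 10 with 1,2‑shift of the vinylic carbon C8a from the carbonyl carbon (future C7) to the diazo carbon (future C4a), so that the seven‑membered ring contracts to the ring C1–C2–C3–C4–C4a–C8a and C7 is pushed out as the carbonyl carbon of vinylketene 13 (Wolff rearrangement). Ketene 13 adds thioalkyne 12 in a regioselective [2+2] cycloaddition to give 14, whose reversible 4π‑electrocyclic opening at 110 °C gives dienylketene 15, 6π‑electrocyclisation (bond C7–C8) gives dienone 16, and tautomerisation gives phenol 17. The closest known reactions are the photochemical Wolff ring contraction of 2‑diazocycloalkanones and the Danheiser benzannulation of acyclic alpha‑diazo enones with hetero‑substituted alkynes, and what is new is their merger on a cyclic 2‑diazo‑7‑methylidene ketone. The carbocycle is closed by the 1,2‑shift (ring contraction), the transient four‑membered ring by [2+2] cycloaddition, and the arene by disrotatory 6π‑electrocyclisation. No lasting stereocentre is created (the spiro centre of 14 is erased), and the two existing ones survive because C1–H and C4–H are never enolisable nor part of the reacting π system, so the cis relation from steps 2 and 3 is carried over. The step needs the Wolff shift to beat a 1,2‑hydride shift from C4–H (secured by the ring‑enforced s‑Z geometry under direct irradiation), one orientation of the alkyne (secured by sulfur polarisation, which bonds the methyl‑bearing carbon to C7 and puts SMe on C5), and the dienylketene geometry with the ketene cis to the methylidene (the other isomer recloses to 14, so the equilibrium drains through 15).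

Step 9
Reactants: 17 (5S,8S)-3,8-dimethyl-4-(methylsulfanyl)-5-(propan-2-yl)-5,6,7,8-tetrahydronaphthalen-2-ol
Product: 18 (5S,8S)-3,8-dimethyl-5-(propan-2-yl)-5,6,7,8-tetrahydronaphthalen-2-ol [(1S,4S)-7-hydroxycalamenene]
Conditions: Raney Ni (W-2), EtOH, reflux
Reagents that add atoms: none
Why: Raney nickel hydrogenolysis of the aryl–sulfur bond (reductive desulfurisation) removes the activating group under neutral conditions that leave the phenol and both benzylic stereocentres untouched.

Step 10
Reactants: 18 (5S,8S)-3,8-dimethyl-5-(propan-2-yl)-5,6,7,8-tetrahydronaphthalen-2-ol (two molecules)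
Product: 19 (5S,5'S,8S,8'S)-3,3',8,8'-tetramethyl-5,5'-di(propan-2-yl)-5,5',6,6',7,7',8,8'-octahydro-[1,1'-binaphthalene]-2,2'-diol (target)
Conditions: t-BuOOt-Bu (1 equiv), FeCl3 (10 mol %), (CF3)2CHOH, rt
Reagents that add atoms: none
Why: Oxidative phenol coupling through the phenoxyl radical: C6 and C4a (ortho and para to OH) are blocked, so carbon–carbon coupling can rearomatise only at C8, which gives the C8–C8' biaryl without involving the four stereocentres.

## Compound list

1 | cycloheptanone | O=C1CCCCCC1 | starting material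
2 | cyclohepta-2,6-dien-1-one | O=C1C=CCCC=C1 | intermediate
3 | (6R)-6-(propan-2-yl)cyclohept-2-en-1-one | O=C1C=CCC[C@@H](C(C)C)C1 | intermediate
4 | methylzinc enolate of cis-(3R,6S)-3-isopropyl-6-methylcycloheptanone, enolate double bond toward the methyl-bearing carbon | C[Zn]OC1=C[C@@H](C)CC[C@@H](C(C)C)C1 | intermediate (not isolated)
5 | {[(3S,6R)-3-methyl-6-(propan-2-yl)cyclohept-1-en-1-yl]oxy}trimethylsilane | C[Si](C)(C)OC1=C[C@@H](C)CC[C@@H](C(C)C)C1 | intermediate
6 | (3S,6R)-2-[(dimethylamino)methyl]-3-methyl-6-(propan-2-yl)cycloheptan-1-one (C2 epimers) | CN(C)CC1C(=O)C[C@H](C(C)C)CC[C@@H]1C | intermediate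
7 | methiodide of 6 (trimethylammonium iodide) | C[N+](C)(C)CC1C(=O)C[C@H](C(C)C)CC[C@@H]1C.[I-] | intermediate (not isolated)
8 | (3S,6R)-3-methyl-2-methylidene-6-(propan-2-yl)cycloheptan-1-one | C=C1C(=O)C[C@H](C(C)C)CC[C@@H]1C | intermediate
9 | (3S,6S)-3-methyl-2-methylidene-6-(propan-2-yl)-7-(trifluoroacetyl)cycloheptan-1-one (C7 epimers/enol) | C=C1C(=O)C(C(=O)C(F)(F)F)[C@H](C(C)C)CC[C@@H]1C | intermediate (not isolated)
10 | (3S,6S)-2-diazo-6-methyl-7-methylidene-3-(propan-2-yl)cycloheptan-1-one | C=C1C(=O)C(=[N+]=[N-])[C@H](C(C)C)CC[C@@H]1C | intermediate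
11 | prop-1-yn-1-ylmagnesium bromide | CC#C[Mg]Br | starting material
12 | 1-(methylsulfanyl)prop-1-yne | CC#CSC | intermediate
13 | [(3S,6S)-3-methyl-2-methylidene-6-(propan-2-yl)cyclohexylidene]methanone (vinylketene) | O=C=C1C(=C)[C@@H](C)CC[C@H]1C(C)C | intermediate (not isolated)
14 | (6S,9S)-2,6-dimethyl-5-methylidene-3-(methylsulfanyl)-9-(propan-2-yl)spiro[3.5]non-2-en-1-one (spiro centre undefined) | CC1=C(SC)C2(C1=O)C(=C)[C@@H](C)CC[C@H]2C(C)C | intermediate (not isolated)
15 | 2-methyl-3-(methylsulfanyl)-3-[(3S,6S)-3-methyl-2-methylidene-6-(propan-2-yl)cyclohexylidene]prop-1-en-1-one, ketene unit cis to the methylidene-bearing ring carbon | O=C=C(C)/C(SC)=C1\C(=C)[C@@H](C)CC[C@H]1C(C)C | intermediate (not isolated)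
16 | (5S,8S)-3,8-dimethyl-4-(methylsulfanyl)-5-(propan-2-yl)-5,6,7,8-tetrahydronaphthalen-2(1H)-one | CC1=C(SC)C2=C(CC1=O)[C@@H](C)CC[C@H]2C(C)C | intermediate (not isolated)
17 | (5S,8S)-3,8-dimethyl-4-(methylsulfanyl)-5-(propan-2-yl)-5,6,7,8-tetrahydronaphthalen-2-ol | Cc1c(SC)c2c(cc1O)[C@@H](C)CC[C@H]2C(C)C | intermediate
18 | (5S,8S)-3,8-dimethyl-5-(propan-2-yl)-5,6,7,8-tetrahydronaphthalen-2-ol, (1S,4S)-7-hydroxycalamenene | Cc1cc2c(cc1O)[C@@H](C)CC[C@H]2C(C)C | intermediate
19 | (5S,5'S,8S,8'S)-3,3',8,8'-tetramethyl-5,5'-di(propan-2-yl)-5,5',6,6',7,7',8,8'-octahydro-[1,1'-binaphthalene]-2,2'-diol | Cc1cc2c(c(-c3c(O)c(C)cc4c3[C@@H](C)CC[C@H]4C(C)C)c1O)[C@@H](C)CC[C@H]2C(C)C | target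

## Step count and risks

Total step count: 10. Longest linear sequence: 9 (steps 1–6 and 8–10).

**Step 8 (proposed new method).**
- What may go wrong: a 1,2‑hydride shift at the carbene stage may compete with the Wolff shift. The hindered ring‑contracted ketene may also be lost to self‑addition because cycloaddition with the thioalkyne is slow.
- Fallback: known chemistry that keeps the ring contraction, sets out from 10 and returns at 18.
- Irradiation of 10 in methanol (classical Wolff ring contraction with capture of the ketene by the solvent) should give methyl (3S,6S)-3-methyl-2-methylidene-6-(propan-2-yl)cyclohexane-1-carboxylate F1.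
- iBu2AlH at −78 °C reduces it to (3S,6S)-3-methyl-2-methylidene-6-(propan-2-yl)cyclohexane-1-carbaldehyde F2.
- A Z‑selective Horner–Wadsworth–Emmons olefination (Ando variant: ethyl 2-(diphenoxyphosphoryl)propanoate, NaH, THF, −78 °C) gives ethyl (2Z)-2-methyl-3-[(3S,6S)-3-methyl-2-methylidene-6-(propan-2-yl)cyclohexyl]prop-2-enoate F3.
- LiOH gives (2Z)-2-methyl-3-[(3S,6S)-3-methyl-2-methylidene-6-(propan-2-yl)cyclohexyl]prop-2-enoic acid F4.
- Ac2O/NaOAc at reflux (dienoic acid benzannulation through the mixed anhydride, a dienylketene and 6π closure) gives (5S,8S)-3,8-dimethyl-5-(propan-2-yl)-5,6,7,8-tetrahydronaphthalen-2-yl acetate F5.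
- K2CO3/MeOH releases 18. In this variant the ester carbon becomes C5, and steps 7 and 9 are not needed.

**Step 6.**
- What may go wrong: conjugate addition and oligomerisation of the exocyclic enone under the basic acylation and amine conditions, or migration of the double bond into the ring with loss of the adjacent stereocentre.
- Fallback: the order is changed so that the methylidene stays masked as the amine. It sets out from 6 and returns at 10.
- Kinetic deprotonation of 6 with LiN(SiMe3)2 at the unsubstituted alpha CH2 and acylation with CF3CO2CH2CF3 gives (3S,6S)-2-[(dimethylamino)methyl]-3-methyl-6-(propan-2-yl)-7-(trifluoroacetyl)cycloheptan-1-one F6.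
- MsN3/Et3N gives (3S,6S)-2-diazo-7-[(dimethylamino)methyl]-6-methyl-3-(propan-2-yl)cycloheptan-1-one F7.
- MeI gives the methiodide of the diazo amino ketone F8.
- Aqueous NaHCO3 unveils the methylidene last, under nearly neutral conditions, to give 10.

**Step 10.**
- What may go wrong: over‑oxidation with loss of the benzylic C4–H (quinone methide formation, which erodes the C4 configuration), carbon–oxygen coupling, or low conversion at the crowded C8.
- Fallback: a non‑oxidative biaryl synthesis that sets out from 18 and returns at 19.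
- N‑Iodosuccinimide (cat. TsOH, MeCN) iodinates the only free position ortho to OH to give (5S,8S)-1-iodo-3,8-dimethyl-5-(propan-2-yl)-5,6,7,8-tetrahydronaphthalen-2-ol F9.
- MeI/K2CO3 gives (1S,4S)-8-iodo-7-methoxy-1,6-dimethyl-4-(propan-2-yl)-1,2,3,4-tetrahydronaphthalene F10.
- Ullmann homocoupling (activated Cu powder, DMF, 140 °C) gives the bis(methyl ether) of 19 F11.
- BBr3 (CH2Cl2, −78 °C to rt) gives 19.

## Further compounds

F1 | step 8 | methyl (3S,6S)-3-methyl-2-methylidene-6-(propan-2-yl)cyclohexane-1-carboxylate | COC(=O)C1C(=C)[C@@H](C)CC[C@H]1C(C)C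
F2 | step 8 | (3S,6S)-3-methyl-2-methylidene-6-(propan-2-yl)cyclohexane-1-carbaldehyde | O=CC1C(=C)[C@@H](C)CC[C@H]1C(C)C
F3 | step 8 | ethyl (2Z)-2-methyl-3-[(3S,6S)-3-methyl-2-methylidene-6-(propan-2-yl)cyclohexyl]prop-2-enoate | CCOC(=O)/C(C)=C\C1C(=C)[C@@H](C)CC[C@H]1C(C)C
F4 | step 8 | (2Z)-2-methyl-3-[(3S,6S)-3-methyl-2-methylidene-6-(propan-2-yl)cyclohexyl]prop-2-enoic acid | OC(=O)/C(C)=C\C1C(=C)[C@@H](C)CC[C@H]1C(C)C
F5 | step 8 | (5S,8S)-3,8-dimethyl-5-(propan-2-yl)-5,6,7,8-tetrahydronaphthalen-2-yl acetate | Cc1cc2c(cc1OC(C)=O)[C@@H](C)CC[C@H]2C(C)C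
F6 | step 6 | (3S,6S)-2-[(dimethylamino)methyl]-3-methyl-6-(propan-2-yl)-7-(trifluoroacetyl)cycloheptan-1-one | CN(C)CC1C(=O)C(C(=O)C(F)(F)F)[C@H](C(C)C)CC[C@@H]1C
F7 | step 6 | (3S,6S)-2-diazo-7-[(dimethylamino)methyl]-6-methyl-3-(propan-2-yl)cycloheptan-1-one | CN(C)CC1C(=O)C(=[N+]=[N-])[C@H](C(C)C)CC[C@@H]1C
F8 | step 6 | methiodide of the diazo amino ketone | C[N+](C)(C)CC1C(=O)C(=[N+]=[N-])[C@H](C(C)C)CC[C@@H]1C.[I-]
F9 | step 10 | (5S,8S)-1-iodo-3,8-dimethyl-5-(propan-2-yl)-5,6,7,8-tetrahydronaphthalen-2-ol | Cc1cc2c(c(I)c1O)[C@@H](C)CC[C@H]2C(C)C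
F10 | step 10 | (1S,4S)-8-iodo-7-methoxy-1,6-dimethyl-4-(propan-2-yl)-1,2,3,4-tetrahydronaphthalene | Cc1cc2c(c(I)c1OC)[C@@H](C)CC[C@H]2C(C)C
F11 | step 10 | bis(methyl ether) of 19 | Cc1cc2c(c(-c3c(OC)c(C)cc4c3[C@@H](C)CC[C@H]4C(C)C)c1OC)[C@@H](C)CC[C@H]2C(C)C
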